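## Structural features

36 is a bicyclo[4.3.0]nonadiene. Cyclohexene ring A (C3a, C4=C5, C6, C7, C7a) is trans-fused through C3a–C7a to cyclopentene ring B (C1=C2, C3). Five stereocentres stand in an unbroken row, C3–C3a–C7a–C7–C6. C6 (ethyl, E-styryl) and C7 (methyl, CO2H) are vicinal quaternary carbons; methyl and ethyl are cis to each other and cis to the C1 branch on C7a. The carboxyl group is neopentyl on both sides, so acyl substitution is very slow. It also lies γ,δ to two trisubstituted alkenes, so strong acid would close lactones. Any CH2O group on C6 sits 1,4 to the C7 carbonyl and can lactonise. The real difficulty is the quaternary pair C6/C7 in fixed relation to the trans fusion and to C3. The key step uses this: once ring B is opened at C1=C2 (C1 then carries a methylidene carbon, here C8), C3a–C7a is the central σ-bond of the 1,5-diene C5=C4–C3a–C7a–C1=C8. The reverse [3,3] shift trades it for C5–C8 and gives a cyclohex-3-en-1-ol (ring C: C5, C8, C1, C7a, C7, C6) that already holds C6 and C7.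

## Logic of the disconnections

36 ⇒ 35. Cut: the O–CH3 bond of the ester. The free acid is acid-sensitive and its carbonyl is shielded, so it is released last. The forward step must attack the methyl carbon, not the acyl carbon.

35 ⇒ 34. Cut: the styrene C=C (C6–CH=CHPh). An alkenyl group on C6 would open a second oxy-Cope path in 28, so the styrene has to come late. The forward olefination must be E-selective on a neopentyl aldehyde that has an ester three atoms away.

34 ⇒ 32 (through 33). No skeletal bond is cut; the aldehyde is drawn back to CH2OPMB. A benzyl-type ether is chosen because a silyl ether would migrate to the neighbouring alkoxide in 28. Demand: 33 must be oxidised before it lactonises.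

32 ⇒ 31. Cut: C1=C2. This removes ring B and the trans fusion as a ring problem. Demand: ring closure between a vinyl and a 1,1-disubstituted alkene on trans neighbours.

31 ⇒ 30. C5–H is drawn back to C5–OTf; this makes C5 an enolate carbon. Demand: reduction of a hindered enol triflate without Heck closure.

30 ⇒ 27. Cut: C3a–C7a; made: C5–C8. Two stereocentres (C3a, C7a) are replaced by one carbinol centre and a Z alkene, and the new ring holds only the quaternary pair. Demand: a [3,3] shift through a bridged boat that beats the [1,3] shift.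

27 ⇒ 17 + 24. Cut: C4–C5. This gives a ketone and an alkenyl iodide of equal weight. Demand: retention of Z geometry and addition to the face of 17 that bears CH2OPMB and CO2Me.

24 ⇒ 18. Cut: both C=C bonds of the skipped diene, leaving a three-carbon chiral-pool unit. Demand: Z-selective iodo-olefination, and no epimerisation of an α-methyl β,γ-unsaturated aldehyde (23).

17 ⇒ 16 ⇒ 10 + 14. Cut: C1=C7a (ring C alkene), then C5–C8 (acyl–allyl bond). The ring is reduced to an open-chain acid that carries only the quaternary pair. Demand: ketone formation at a neopentyl acyl carbon without base, and ring closure onto a 1,1-disubstituted alkene.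

10 ⇒ 8. Cut: C6–C7. This is the simplifying step for the quaternary pair: both centres come from one [3,3] shift of an allylic ester. Demand: a defined tetrasubstituted ketene acetal (9), a defined Z-enoate and a chair transition state.

8 ⇒ 4 + 5; 4 ⇒ 1; 14 ⇒ 11. Cut: the ester C–O bond and the enoate C=C (through 6 and 7); the acid goes back to a malonate and the stannane to an enal. All are functional-group steps on bought materials; the only chirality that must be bought is in 5 and 18.

## Other disconnections considered

Alternative 1: Cut C5–C6, with the C6 side chain drawn back to C(Et)=CH–CH2Ph on C7. Forward: zerovalent palladium inserts into the C5–I bond of the (Z)-alkenyl iodide A1. A 6-exo-trig carbopalladation of the trisubstituted alkene closes ring A and makes quaternary C6. The resulting alkylpalladium has β-hydrogens only on the benzylic CH2, so elimination can only give the styrene, as the methyl ester A2 (identical with 35).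
- In its favour: C6 and the E-styrene appear in one step with no masked aldehyde. The reaction class is well established, which is better than the chosen key step. The end game is two to three steps shorter, which is also better.
- Against: C6 is made next to quaternary C7 by insertion into a hindered alkene. Its configuration rests on which rotamer about the C7–alkene bond reacts, and nothing in A1 clearly favours one face. Slow insertion invites reduction of the C–I bond and migration of the product double bond. A1 still needs ring B with C3, C3a, C7a and quaternary C7, which is no simpler than 27.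
- Comparison: on structure, the two quaternary centres are made in separate steps (easier bond by bond) but C6 is less controlled; in the chosen plan both come from one chair Claisen. On mechanism it is equal or better in reliability and worse in stereochemical predictability. On step economy it is about equal overall.

Alternative 2: Cut C7–C7a and C3a–C4. Forward: Et2AlCl activates acyl oxazolidinone A4, which adds endo across the diene termini of 2-pyrone A3 to give the bridged lactone A5.
- In its favour: it is convergent, which is better than the chosen plan. C7, C7a and C3a are set in one step, the trans relation follows from the E dienophile and the absolute sense from the auxiliary; on absolute control it is the equal of the chosen plan. The lactone bridge is a latent C7 carboxyl and an allylic leaving group, so an anti SN2′ ethyl transfer from copper to C6 could make the second quaternary centre cis to the C7 methyl and move the alkene to C4=C5.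
- Against: a 2-pyrone is a reluctant diene and the acyl imide is electron-poor, so the polarity is mismatched. The bridge is lost as CO2 on warming. Regiochemistry at a fully substituted diene terminus is not assured. In A5 the carbon on C3a is a plain ethyl group, so C3 has neither its stereocentre nor a handle for ring B, and C6 is still trigonal.
- Comparison: on structure it solves C7 and the fusion but leaves C6, C3 and ring B open, whereas the chosen route has all five centres when the key step is over. On mechanism it is a known cycloaddition class and so better founded. On step economy it is worse after the key step.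

Alternative 3: Cut both ring alkenes, C1=C2 and C4=C5. Forward: the ruthenium carbene closes ring B from the C3 vinyl and C1 methylidene groups of pentaene A6. It then closes ring A from the C4 isopropenyl group and one of the two vinyl groups on C6, giving A7.
- In its favour: this is the most dependable bond-forming reaction of the four plans, which is better than the chosen key step. There are no oxidation-state changes. The remaining vinyl group is one cross-metathesis or coupling away from the styrene, so the end game is shorter, which is also better.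
- Against: C6 becomes a stereocentre only through the choice between two diastereotopic vinyl groups, guided by nothing larger than ethyl versus vinyl. A C6 vinyl group and the C1 methylidene group can close a five-membered ring across C6–C7–C7a–C1, which competes with both intended closures. A6 carries four contiguous stereocentres and a divinyl carbon next to quaternary C7 in an open chain.
- Comparison: on structure all difficulty is pushed into an acyclic precursor. On mechanism it is equal or better in reliability and clearly worse in control of C6. On step economy it is better after the key step and worse before it.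

Key step: step 18

Remark on the chemistry: the configurations of 27 and 30 were checked centre by centre against 36 and agree (27: alkenyl group cis to CO2Me and CH2OPMB, hydroxyl trans to the ester, Z alkene, R side-chain centre), so no structure is corrected.

Remark on the design: PMB ether and methyl ester are kept in 27 (a silyl ether would migrate to the alkoxide; only a methyl ester can be cleaved by SN2 attack). The improvements are KN(SiMe3)2 in place of KH, because the Z alkene holds the doubly allylic C3–H next to the oxyanion, and oxidation of 33 without isolation.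

PMB = 4-methoxybenzyl. C8 = the methylidene carbon on C1 that leaves as ethene in step 20.

## Steps

Step 1
Reactants: 1 diethyl 2-ethylpropanedioate
Product: 2 2-ethylpropane-1,3-diol
Conditions: LiAlH4, THF, 0 °C → reflux; Fieser work-up
Reagents that add atoms: none
Why: Hydride reduction of both ester groups (LiAlH4 ester reduction) gives the symmetric diol; no stereocentre is involved.

Step 2
Reactants: 2 2-ethylpropane-1,3-diol
Product: 3 rac-2-{[(4-methoxybenzyl)oxy]methyl}butan-1-ol
Conditions: NaH (1.0 equiv), 4-methoxybenzyl chloride (1.0 equiv), n-Bu4NI (cat.), THF/DMF, 0 °C → rt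
Reagents that add atoms: 4-methoxybenzyl chloride, COc1ccc(CCl)cc1
Why: Williamson ether synthesis on the monosodium alkoxide of a symmetric diol stops largely after one alkylation. The new centre is racemic on purpose, because it is erased by enolisation in step 7.

Step 3
Reactants: 3 rac-2-{[(4-methoxybenzyl)oxy]methyl}butan-1-ol
Product: 4 rac-2-{[(4-methoxybenzyl)oxy]methyl}butanoic acid
Conditions: TEMPO (cat.), PhI(OAc)2, MeCN/H2O (1:1), rt
Reagents that add atoms: water, O
Why: Nitroxyl-catalysed oxidation of the primary alcohol proceeds through the aldehyde hydrate to the acid; the PMB ether is inert to the oxoammonium ion under these conditions.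

Step 4
Reactants: 4 rac-2-{[(4-methoxybenzyl)oxy]methyl}butanoic acid; 5 (R)-but-3-en-2-ol
Product: 6 (R)-but-3-en-2-yl 2-{[(4-methoxybenzyl)oxy]methyl}butanoate (both epimers at C2 of the acyl part)
Conditions: EDC·HCl, DMAP (cat.), CH2Cl2, 0 °C → rt
Reagents that add atoms: none
Why: Carbodiimide (Steglich) esterification acylates the alcohol oxygen, so the carbinol centre of 5 is carried over unchanged.

Step 5
Reactants: 6 (R)-but-3-en-2-yl 2-{[(4-methoxybenzyl)oxy]methyl}butanoate
Product: 7 (R)-1-oxopropan-2-yl 2-{[(4-methoxybenzyl)oxy]methyl}butanoate (both epimers at C2 of the acyl part)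
Conditions: OsO4 (2 mol %), NaIO4, 2,6-lutidine, 1,4-dioxane/H2O (3:1), rt
Reagents that add atoms: sodium periodate, [Na+].[O-]I(=O)(=O)=O; water, O
Why: Lemieux–Johnson cleavage (dihydroxylation, then periodate cleavage) turns the vinyl group into the aldehyde. Lutidine keeps the medium neutral, so the α-acyloxy centre should not epimerise and the PMB ether survives, which ozone would not guarantee.

Step 6
Reactants: 7 (R)-1-oxopropan-2-yl 2-{[(4-methoxybenzyl)oxy]methyl}butanoate
Product: 8 methyl (2Z,4R)-4-[(2-{[(4-methoxybenzyl)oxy]methyl}butanoyl)oxy]-2-methylpent-2-enoate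
Conditions: methyl 2-[bis(2,2,2-trifluoroethoxy)phosphoryl]propanoate, KN(SiMe3)2, 18-crown-6, THF, −78 °C
Reagents that add atoms: methyl 2-[bis(2,2,2-trifluoroethoxy)phosphoryl]propanoate, COC(=O)C(C)P(=O)(OCC(F)(F)F)OCC(F)(F)F
Why: Still–Gennari olefination: the electron-poor phosphonate with a dissociated potassium counter-ion eliminates from the kinetic syn adduct and gives the Z trisubstituted enoate. The Z ester cannot lactonise because its γ-oxygen is already acylated.

Step 7
Reactants: 8 methyl (2Z,4R)-4-[(2-{[(4-methoxybenzyl)oxy]methyl}butanoyl)oxy]-2-methylpent-2-enoate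
Product: 10 (2S,3R,4E)-2-ethyl-3-(methoxycarbonyl)-2-{[(4-methoxybenzyl)oxy]methyl}-3-methylhex-4-enoic acid, via silyl ketene acetal 9 (not isolated)
Conditions: LiN(i-Pr)2, Me3SiCl (present from the start), THF, −78 °C → rt, then 60 °C; dilute aqueous HCl work-up
Reagents that add atoms: none
Why: Ireland–Claisen rearrangement: deprotonation with lithium held between the ester and PMB ether oxygens should give ketene acetal 9 with CH2OPMB cis to OSiMe3 and ethyl on the side of the allylic oxygen. In the chair with the carbinol methyl equatorial, ethyl and the Z ester group are axial; this joins C6 and C7 with methyl/ethyl and CH2OPMB/CO2Me pairwise syn, and the (R)-carbinol fixes the absolute sense (C6 S, C7 R) and leaves an E-propenyl group. A1,3 strain in the Z-enoate keeps its γ-H in the alkene plane, which should suppress γ-deprotonation.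

Step 8
Reactants: 11 2-methylidenebutanal
Product: 12 2-methylidenebutan-1-ol
Conditions: NaBH4, CeCl3·7H2O, MeOH, 0 °C
Reagents that add atoms: none
Why: Luche reduction delivers hydride to the carbonyl carbon only, giving the allylic alcohol without conjugate reduction.

Step 9
Reactants: 12 2-methylidenebutan-1-ol
Product: 14 tributyl(2-methylidenebutyl)stannane, via allylic mesylate 13 (not isolated)
Conditions: MsCl, Et3N, THF, −20 °C; then Bu3SnLi (from Bu3SnH and LiN(i-Pr)2), THF, −78 → 0 °C
Reagents that add atoms: tributyltin hydride, CCCC[SnH](CCCC)CCCC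
Why: Sulfonylation followed by substitution with the stannyl anion; direct and allylic attack give the same product because the allyl unit is symmetric about C2.

Step 10
Reactants: 10 (2S,3R,4E)-2-ethyl-3-(methoxycarbonyl)-2-{[(4-methoxybenzyl)oxy]methyl}-3-methylhex-4-enoic acid; 14 tributyl(2-methylidenebutyl)stannane
Product: 16 methyl (2R,3S)-3-ethyl-3-{[(4-methoxybenzyl)oxy]methyl}-2-methyl-6-methylidene-4-oxo-2-[(1E)-prop-1-en-1-yl]octanoate, via acid chloride 15 (not isolated)
Conditions: 1-chloro-N,N,2-trimethylprop-1-en-1-amine, CH2Cl2, 0 °C → rt; then 14, Pd2(dba)3 (2.5 mol %), P(2-furyl)3, THF, 50 °C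
Reagents that add atoms: none
Why: The α-chloroenamine makes the acid chloride without HCl, so the PMB ether is safe. Migita–Kosugi–Stille acylation (oxidative addition of the acyl chloride to zerovalent palladium, allyl transfer from tin, reductive elimination) then gives the β,γ-unsaturated ketone without base and without over-addition; the quaternary centres are spectators.

Step 11
Reactants: 16 methyl (2R,3S)-3-ethyl-3-{[(4-methoxybenzyl)oxy]methyl}-2-methyl-6-methylidene-4-oxo-2-[(1E)-prop-1-en-1-yl]octanoate
Product: 17 methyl (1R,6S)-3,6-diethyl-6-{[(4-methoxybenzyl)oxy]methyl}-1-methyl-5-oxocyclohex-2-ene-1-carboxylate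
Conditions: second-generation Hoveyda–Grubbs catalyst (5 mol %), 1,4-benzoquinone (10 mol %), toluene, 80 °C
Reagents that add atoms: none
Why: Ring-closing metathesis between the propenyl and 2-ethylallyl groups forms the trisubstituted ring alkene C1=C7a of ring C with loss of propene. The two quaternary carbons pre-organise the chain, and benzoquinone suppresses hydride-induced migration of the β,γ-alkene.

Step 12
Reactants: 18 methyl (R)-3-hydroxy-2-methylpropanoate
Product: 19 methyl (R)-3-[(tert-butyldimethylsilyl)oxy]-2-methylpropanoate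
Conditions: t-BuMe2SiCl, imidazole, CH2Cl2, rt
Reagents that add atoms: tert-butyldimethylsilyl chloride, CC(C)(C)[Si](C)(C)Cl
Why: Standard silylation of the primary alcohol; the stereocentre is not involved.

Step 13
Reactants: 19 methyl (R)-3-[(tert-butyldimethylsilyl)oxy]-2-methylpropanoate
Product: 20 (R)-3-[(tert-butyldimethylsilyl)oxy]-2-methylpropanal
Conditions: i-Bu2AlH (1.05 equiv), CH2Cl2, −78 °C; Rochelle salt work-up
Reagents that add atoms: none
Why: Partial ester reduction stops at the aluminium hemiacetal at −78 °C; cold work-up gives the aldehyde with the α-centre intact.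

Step 14
Reactants: 20 (R)-3-[(tert-butyldimethylsilyl)oxy]-2-methylpropanal
Product: 21 tert-butyl{[(2S,3Z)-4-iodo-2-methylpent-3-en-1-yl]oxy}dimethylsilane
Conditions: Ph3P(Et)I, n-BuLi, THF; I2, −78 °C; NaN(SiMe3)2, −20 °C; then 20, −78 °C
Reagents that add atoms: ethyltriphenylphosphonium iodide, CC[P+](c1ccccc1)(c1ccccc1)c1ccccc1.[I-]; iodine, II
Why: Stork–Zhao olefination: the α-iodo ylide reacts through the cis oxaphosphetane and places iodine cis to the alkyl chain (Z). The descriptor changes from R to S only because CH2OSi now outranks the alkenyl carbon.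

Step 15
Reactants: 21 tert-butyl{[(2S,3Z)-4-iodo-2-methylpent-3-en-1-yl]oxy}dimethylsilane
Product: 22 (2S,3Z)-4-iodo-2-methylpent-3-en-1-ol
Conditions: HF·pyridine, THF/pyridine, 0 °C → rt
Reagents that add atoms: none
Why: Fluoride-driven Si–O cleavage under buffered conditions leaves the alkenyl iodide and the allylic stereocentre untouched.

Step 16
Reactants: 22 (2S,3Z)-4-iodo-2-methylpent-3-en-1-ol
Product: 24 (2Z,4R)-2-iodo-4-methylhexa-2,5-diene, via β,γ-unsaturated aldehyde 23 (not isolated)
Conditions: Dess–Martin periodinane, NaHCO3, CH2Cl2, 0 °C; filtered solution added to Ph3P=CH2 (from Ph3PCH3Br and KN(SiMe3)2), THF, −78 → 0 °C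
Reagents that add atoms: methyltriphenylphosphonium bromide, C[P+](c1ccccc1)(c1ccccc1)c1ccccc1.[Br-]
Why: Buffered periodinane oxidation followed at once by Wittig methylenation at low temperature. Aldehyde 23 is α-chiral and β,γ-unsaturated, so it is never isolated and meets the ylide cold to keep C3 intact.

Step 17
Reactants: 24 (2Z,4R)-2-iodo-4-methylhexa-2,5-diene; 17 methyl (1R,6S)-3,6-diethyl-6-{[(4-methoxybenzyl)oxy]methyl}-1-methyl-5-oxocyclohex-2-ene-1-carboxylate
Product: 27 methyl (1R,5S,6S)-3,6-diethyl-5-hydroxy-6-{[(4-methoxybenzyl)oxy]methyl}-1-methyl-5-[(2Z,4R)-4-methylhexa-2,5-dien-2-yl]cyclohex-2-ene-1-carboxylate, via alkenyllithium 25 (not isolated), via alkenylcerium dichloride 26 (not isolated)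
Conditions: 24, t-BuLi (2.0 equiv), Et2O, −78 °C; CeCl3 (dried), THF, −78 °C; then 17, −78 °C; aqueous NH4Cl
Reagents that add atoms: none
Why: Iodine–lithium exchange keeps the alkene geometry, and the trivalent cerium reagent adds to the hindered, enolisable ketone while ignoring the neopentyl ester (organocerium 1,2-addition). Cerium bridging C=O and the PMB ether oxygen should hold CH2OPMB in the carbonyl plane and the C6 ethyl group axial, so the alkenyl group enters anti to ethyl. This puts it cis to CH2OPMB and CO2Me and the new hydroxyl trans to the ester (C5 S).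

Step 18
Reactants: 27 methyl (1R,5S,6S)-3,6-diethyl-5-hydroxy-6-{[(4-methoxybenzyl)oxy]methyl}-1-methyl-5-[(2Z,4R)-4-methylhexa-2,5-dien-2-yl]cyclohex-2-ene-1-carboxylate
Product: 30 methyl (1R,2S,5S,6R)-6-(but-1-en-2-yl)-5-[(2R)-but-3-en-2-yl]-2-ethyl-2-{[(4-methoxybenzyl)oxy]methyl}-1,4-dimethyl-3-{[(trifluoromethyl)sulfonyl]oxy}cyclohex-3-ene-1-carboxylate, via potassium alkoxide 28 (not isolated), via potassium enolate 29 (not isolated)
Conditions: KN(SiMe3)2 (1.2 equiv), 18-crown-6, THF, −20 °C → rt (40 °C if needed); then PhNTf2, −78 → 0 °C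
Reagents that add atoms: N-phenylbis(trifluoromethanesulfonimide), O=S(=O)(N(c1ccccc1)S(=O)(=O)C(F)(F)F)C(F)(F)F
Why: Proposed new method: the base and crown ether give the loosely paired potassium alkoxide 28, whose oxyanion weakens C5–C8, and a suprafacial [3,3] shift of the 1,5-diene C3a=C4–C5(O–)–C8–C1=C7a forms C3a–C7a as C5–C8 breaks, giving enolate 29 (C4=C5–O–), which PhNTf2 traps on oxygen. The closest known reaction type is the anionic oxy-Cope rearrangement of bridged 1,5-dien-3-olates forced through boat transition states; new here is that the two-carbon unit C6–C7 ties C5 to C7a, so one cyclohexene is exchanged for another. Ring A is closed by the sigmatropic bond formation itself: the fragments C3a–C4–C5 and C7a–C1–C8 face each other in a boat, and C6–C7 is the third bridge of a bicyclo[2.2.2]octane-like array. C7a is controlled by the C5 carbinol centre from step 17, since the alkenyl group can reach C7a only on its own face of ring C, which leaves the C1 branch cis to the C7 methyl and C6 ethyl groups. C3a is controlled by the Z geometry of the alkenyl group: in the boat the C3 branch on C3a and C7 on C7a are the two inside substituents and eclipse each other, so H3a and H7a end anti and the two arms trans, while C3 is a spectator. The step needs the concerted shift to beat the dissociative path (retro-allylation to an enone and an allyl anion that recombines at C8, the [1,3] shift to a cyclooctenone) and to beat deprotonation of the doubly allylic C3–H; the boat twisted so that C4 approaches C1 is the only geometry in which the breaking and forming bonds both overlap with the π systems, the crown ether and low temperature favour the concerted path, and the amide base is far less aggressive towards C–H bonds than KH. Lactonisation cannot interfere because O– on C5 is trans to CO2Me on C7, silyl migration is excluded by the PMB ether, and the C6 substituent has no π bond that could start a second oxy-Cope path.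

Step 19
Reactants: 30 methyl (1R,2S,5S,6R)-6-(but-1-en-2-yl)-5-[(2R)-but-3-en-2-yl]-2-ethyl-2-{[(4-methoxybenzyl)oxy]methyl}-1,4-dimethyl-3-{[(trifluoromethyl)sulfonyl]oxy}cyclohex-3-ene-1-carboxylate
Product: 31 methyl (1R,2S,5S,6R)-6-(but-1-en-2-yl)-5-[(2R)-but-3-en-2-yl]-2-ethyl-2-{[(4-methoxybenzyl)oxy]methyl}-1,4-dimethylcyclohex-3-ene-1-carboxylate
Conditions: Pd(OAc)2 (5 mol %), PPh3, HCO2H, n-Bu3N, DMF, 60 °C
Reagents that add atoms: none
Why: Palladium-catalysed formate reduction of the enol triflate: oxidative addition to zerovalent palladium, formate exchange, loss of CO2 and reductive elimination of C5–H. Heck closure onto either terminal alkene would need a bridgehead alkene and should not compete.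

Step 20
Reactants: 31 methyl (1R,2S,5S,6R)-6-(but-1-en-2-yl)-5-[(2R)-but-3-en-2-yl]-2-ethyl-2-{[(4-methoxybenzyl)oxy]methyl}-1,4-dimethylcyclohex-3-ene-1-carboxylate
Product: 32 methyl (3R,3aS,6S,7R,7aR)-1,6-diethyl-6-{[(4-methoxybenzyl)oxy]methyl}-3,4,7-trimethyl-3a,6,7,7a-tetrahydro-3H-indene-7-carboxylate
Conditions: second-generation Hoveyda–Grubbs catalyst (5 mol %), CH2Cl2, 40 °C
Reagents that add atoms: none
Why: Ring-closing metathesis of the C3 vinyl group with the C1 methylidene group forms the trisubstituted C1=C2 bond and ring B with loss of ethene. The two arms are trans-diequatorial neighbours, and the trisubstituted C4=C5 bond is too hindered to take part.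

Step 21
Reactants: 32 methyl (3R,3aS,6S,7R,7aR)-1,6-diethyl-6-{[(4-methoxybenzyl)oxy]methyl}-3,4,7-trimethyl-3a,6,7,7a-tetrahydro-3H-indene-7-carboxylate
Product: 34 methyl (3R,3aS,6S,7R,7aR)-1,6-diethyl-6-formyl-3,4,7-trimethyl-3a,6,7,7a-tetrahydro-3H-indene-7-carboxylate, via primary alcohol 33 (not isolated)
Conditions: DDQ, CH2Cl2/pH 7 buffer, 0 °C; dried organic phase treated directly with Dess–Martin periodinane, NaHCO3, 0 °C → rt
Reagents that add atoms: none
Why: Oxidative PMB cleavage (hydride abstraction to the oxocarbenium ion, then hydrolysis) followed at once by periodinane oxidation. Alcohol 33 is not isolated because its hydroxyl is 1,4 to the C7 ester carbonyl and would close a γ-lactone on standing.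

Step 22
Reactants: 34 methyl (3R,3aS,6S,7R,7aR)-1,6-diethyl-6-formyl-3,4,7-trimethyl-3a,6,7,7a-tetrahydro-3H-indene-7-carboxylate
Product: 35 methyl (3R,3aS,6S,7R,7aR)-1,6-diethyl-3,4,7-trimethyl-6-[(E)-2-phenylethenyl]-3a,6,7,7a-tetrahydro-3H-indene-7-carboxylate
Conditions: 5-(benzylsulfonyl)-1-phenyl-1H-tetrazole, KN(SiMe3)2, DME, −60 °C → rt
Reagents that add atoms: 5-(benzylsulfonyl)-1-phenyl-1H-tetrazole, O=S(=O)(Cc1ccccc1)c1nnnn1-c1ccccc1
Why: Julia–Kocienski olefination: the metallated benzyl sulfone adds to the non-enolisable neopentyl aldehyde, and Smiles rearrangement with loss of SO2 and the tetrazolone gives the alkene. E geometry is expected for a hindered aldehyde with a semi-stabilised sulfonyl anion.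

Step 23
Reactants: 35 methyl (3R,3aS,6S,7R,7aR)-1,6-diethyl-3,4,7-trimethyl-6-[(E)-2-phenylethenyl]-3a,6,7,7a-tetrahydro-3H-indene-7-carboxylate
Product: 36 (3R,3aS,6S,7R,7aR)-1,6-diethyl-3,4,7-trimethyl-6-[(E)-2-phenylethenyl]-3a,6,7,7a-tetrahydro-3H-indene-7-carboxylic acid (24-nor-spiculoic acid B)
Conditions: n-PrSLi (5 equiv), HMPA, rt; then cold 0.5 M HCl to pH 3
Reagents that add atoms: none
Why: SN2 dealkylation: the soft thiolate attacks the methyl carbon of the ester, so the acyl carbon shielded by two quaternary centres need not be reached. No strong acid or heat touches the lactonisation-prone diene acid, and no stereocentre is affected.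

## Compound list

1 | diethyl 2-ethylpropanedioate | CCOC(=O)C(CC)C(=O)OCC | starting material
2 | 2-ethylpropane-1,3-diol | CCC(CO)CO | intermediate
3 | rac-2-{[(4-methoxybenzyl)oxy]methyl}butan-1-ol | CCC(CO)COCc1ccc(OC)cc1 | intermediate
4 | rac-2-{[(4-methoxybenzyl)oxy]methyl}butanoic acid | CCC(COCc1ccc(OC)cc1)C(=O)O | intermediate
5 | (R)-but-3-en-2-ol | O[C@H](C)C=C | starting material
6 | (R)-but-3-en-2-yl 2-{[(4-methoxybenzyl)oxy]methyl}butanoate (both epimers at C2 of the acyl part) | CCC(COCc1ccc(OC)cc1)C(=O)O[C@H](C)C=C | intermediate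
7 | (R)-1-oxopropan-2-yl 2-{[(4-methoxybenzyl)oxy]methyl}butanoate (both epimers at C2 of the acyl part) | CCC(COCc1ccc(OC)cc1)C(=O)O[C@H](C)C=O | intermediate
8 | methyl (2Z,4R)-4-[(2-{[(4-methoxybenzyl)oxy]methyl}butanoyl)oxy]-2-methylpent-2-enoate | CCC(COCc1ccc(OC)cc1)C(=O)O[C@H](C)/C=C(/C)C(=O)OC | intermediate
9 | trimethylsilyl ketene acetal of 8 (CH2OPMB cis to OSiMe3; not isolated) | CC/C(COCc1ccc(OC)cc1)=C(/O[Si](C)(C)C)O[C@H](C)/C=C(/C)C(=O)OC | intermediate
10 | (2S,3R,4E)-2-ethyl-3-(methoxycarbonyl)-2-{[(4-methoxybenzyl)oxy]methyl}-3-methylhex-4-enoic acid | C/C=C/[C@@](C)(C(=O)OC)[C@@](C(=O)O)(CC)COCc1ccc(OC)cc1 | intermediate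
11 | 2-methylidenebutanal (2-ethylacrolein) | C=C(CC)C=O | starting material
12 | 2-methylidenebutan-1-ol | C=C(CC)CO | intermediate
13 | 2-methylidenebutyl methanesulfonate (not isolated) | C=C(CC)COS(C)(=O)=O | intermediate
14 | tributyl(2-methylidenebutyl)stannane | C=C(CC)C[Sn](CCCC)(CCCC)CCCC | intermediate
15 | (2S,3R,4E)-2-ethyl-3-(methoxycarbonyl)-2-{[(4-methoxybenzyl)oxy]methyl}-3-methylhex-4-enoyl chloride (not isolated) | C/C=C/[C@@](C)(C(=O)OC)[C@@](C(=O)Cl)(CC)COCc1ccc(OC)cc1 | intermediate
16 | methyl (2R,3S)-3-ethyl-3-{[(4-methoxybenzyl)oxy]methyl}-2-methyl-6-methylidene-4-oxo-2-[(1E)-prop-1-en-1-yl]octanoate | C/C=C/[C@@](C)(C(=O)OC)[C@@](C(=O)CC(=C)CC)(CC)COCc1ccc(OC)cc1 | intermediate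
17 | methyl (1R,6S)-3,6-diethyl-6-{[(4-methoxybenzyl)oxy]methyl}-1-methyl-5-oxocyclohex-2-ene-1-carboxylate | O=C1CC(CC)=C[C@@](C)(C(=O)OC)[C@@]1(CC)COCc2ccc(OC)cc2 | intermediate
18 | methyl (R)-3-hydroxy-2-methylpropanoate | COC(=O)[C@H](C)CO | starting material
19 | methyl (R)-3-[(tert-butyldimethylsilyl)oxy]-2-methylpropanoate | COC(=O)[C@H](C)CO[Si](C)(C)C(C)(C)C | intermediate
20 | (R)-3-[(tert-butyldimethylsilyl)oxy]-2-methylpropanal | O=C[C@H](C)CO[Si](C)(C)C(C)(C)C | intermediate
21 | tert-butyl{[(2S,3Z)-4-iodo-2-methylpent-3-en-1-yl]oxy}dimethylsilane | I/C(C)=C\[C@H](C)CO[Si](C)(C)C(C)(C)C | intermediate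
22 | (2S,3Z)-4-iodo-2-methylpent-3-en-1-ol | I/C(C)=C\[C@H](C)CO | intermediate
23 | (2S,3Z)-4-iodo-2-methylpent-3-enal (not isolated) | I/C(C)=C\[C@H](C)C=O | intermediate
24 | (2Z,4R)-2-iodo-4-methylhexa-2,5-diene | I/C(C)=C\[C@H](C)C=C | intermediate
25 | [(4R)-4-methylhexa-2,5-dien-2-yl]lithium, lithium cis to C4 (not isolated) | [Li]/C(C)=C\[C@H](C)C=C | intermediate
26 | dichloro[(4R)-4-methylhexa-2,5-dien-2-yl]cerium, cerium cis to C4 (not isolated) | Cl[Ce](Cl)/C(C)=C\[C@H](C)C=C | intermediate
27 | methyl (1R,5S,6S)-3,6-diethyl-5-hydroxy-6-{[(4-methoxybenzyl)oxy]methyl}-1-methyl-5-[(2Z,4R)-4-methylhexa-2,5-dien-2-yl]cyclohex-2-ene-1-carboxylate | O[C@]1(/C(C)=C\[C@H](C)C=C)CC(CC)=C[C@@](C)(C(=O)OC)[C@@]1(CC)COCc1ccc(OC)cc1 | intermediate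
28 | potassium alkoxide of 27 (not isolated) | [K+].[O-][C@]1(/C(C)=C\[C@H](C)C=C)CC(CC)=C[C@@](C)(C(=O)OC)[C@@]1(CC)COCc1ccc(OC)cc1 | intermediate
29 | potassium enolate, the C5-olate corresponding to 30 (not isolated) | [K+].C=C(CC)[C@H]1[C@H]([C@H](C)C=C)C(C)=C([O-])[C@@](COCc2ccc(OC)cc2)(CC)[C@]1(C)C(=O)OC | intermediate
30 | methyl (1R,2S,5S,6R)-6-(but-1-en-2-yl)-5-[(2R)-but-3-en-2-yl]-2-ethyl-2-{[(4-methoxybenzyl)oxy]methyl}-1,4-dimethyl-3-{[(trifluoromethyl)sulfonyl]oxy}cyclohex-3-ene-1-carboxylate | C=C(CC)[C@H]1[C@H]([C@H](C)C=C)C(C)=C(OS(=O)(=O)C(F)(F)F)[C@@](COCc2ccc(OC)cc2)(CC)[C@]1(C)C(=O)OC | intermediate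
31 | methyl (1R,2S,5S,6R)-6-(but-1-en-2-yl)-5-[(2R)-but-3-en-2-yl]-2-ethyl-2-{[(4-methoxybenzyl)oxy]methyl}-1,4-dimethylcyclohex-3-ene-1-carboxylate | C=C(CC)[C@H]1[C@H]([C@H](C)C=C)C(C)=C[C@@](COCc2ccc(OC)cc2)(CC)[C@]1(C)C(=O)OC | intermediate
32 | methyl (3R,3aS,6S,7R,7aR)-1,6-diethyl-6-{[(4-methoxybenzyl)oxy]methyl}-3,4,7-trimethyl-3a,6,7,7a-tetrahydro-3H-indene-7-carboxylate | CCC1=C[C@@H](C)[C@@H]2C(C)=C[C@@](COCc3ccc(OC)cc3)(CC)[C@](C)(C(=O)OC)[C@@H]12 | intermediate
33 | methyl (3R,3aS,6S,7R,7aR)-1,6-diethyl-6-(hydroxymethyl)-3,4,7-trimethyl-3a,6,7,7a-tetrahydro-3H-indene-7-carboxylate (not isolated) | CCC1=C[C@@H](C)[C@@H]2C(C)=C[C@@](CO)(CC)[C@](C)(C(=O)OC)[C@@H]12 | intermediate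
34 | methyl (3R,3aS,6S,7R,7aR)-1,6-diethyl-6-formyl-3,4,7-trimethyl-3a,6,7,7a-tetrahydro-3H-indene-7-carboxylate | CCC1=C[C@@H](C)[C@@H]2C(C)=C[C@@](C=O)(CC)[C@](C)(C(=O)OC)[C@@H]12 | intermediate
35 | methyl (3R,3aS,6S,7R,7aR)-1,6-diethyl-3,4,7-trimethyl-6-[(E)-2-phenylethenyl]-3a,6,7,7a-tetrahydro-3H-indene-7-carboxylate | CCC1=C[C@@H](C)[C@@H]2C(C)=C[C@@](/C=C/c3ccccc3)(CC)[C@](C)(C(=O)OC)[C@@H]12 | intermediate
36 | (3R,3aS,6S,7R,7aR)-1,6-diethyl-3,4,7-trimethyl-6-[(E)-2-phenylethenyl]-3a,6,7,7a-tetrahydro-3H-indene-7-carboxylic acid (24-nor-spiculoic acid B) | CCC1=C[C@@H](C)[C@@H]2C(C)=C[C@@](/C=C/c3ccccc3)(CC)[C@](C)(C(=O)O)[C@@H]12 | target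

## Step count and least certain steps

Total step count: 23. Longest linear sequence: 16 steps (1–7, 10, 11, 17–23).

The least certain steps are 18, 7, 17 and 22.

**Step 18 (key step, no direct precedent).**
- What may go wrong: the alkoxide may dissociate by retro-allylation and recombine at C8 (ring expansion by a [1,3] shift) or not recombine at all, instead of taking the concerted path through the strained bridged boat. Slow rearrangement would also give time for base-induced migration of the skipped diene and loss of the C3 configuration.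
- Fallback (known reactions only): it sets out from acid 10 and returns at triflate 30. It does the dissociative sequence on purpose, with a silicon-controlled allyl donor.
  - Chloride 15 with HN(OMe)Me·HCl/pyridine gives the N-methoxy-N-methylamide F1.
  - OsO4/NaIO4 cleaves the propenyl group to the C7 aldehyde F2.
  - Wittig reaction with Ph3P=C(Et)CH2SiMe3 gives the allylsilane F3.
  - Alkenyllithium 25 adds to the amide to give the enone F4.
  - EtAlCl2 (toluene, −78 → 0 °C) triggers an intramolecular Hosomi–Sakurai reaction: the γ-carbon of the allylsilane (C7a) adds to the β-carbon of the enone (C3a), closing ring A and leaving the C1 methylidene group. This gives the cyclohexanone F5.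
  - F5 can enolise only towards C4, so KN(SiMe3)2/PhNTf2 gives 30.
  - The trans arrangement of the two new arms is expected from a chair-like closure. The face relative to C7 is less secure than in step 18, so isomers may have to be separated.

**Step 7.**
- What may go wrong: incomplete chelation during enolisation would give the other ketene acetal geometry and so the C6 epimer. β-Elimination of the PMB oxide from the lithium enolate, or conjugate addition of the enolate to the enoate before silylation, would consume material.
- Fallback: it sets out from alcohol 5 and returns at acid 10. Both alkene geometries are fixed in an isolable precursor instead of in an enolate.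
  - Cross-metathesis of 5 with methyl methacrylate (second-generation Hoveyda–Grubbs catalyst) gives the E hydroxy enoate F6.
  - Mitsunobu O-alkylation of the enol form of allyl 2-formylbutanoate with F6 inverts the carbinol and gives the (E)-3-alkoxyacrylate F7.
  - A thermal Claisen rearrangement (xylene, 140–180 °C), chair with methyl equatorial, gives the aldehyde F8 with both quaternary centres.
  - Reductive etherification (4-methoxybenzyl trimethylsilyl ether, Et3SiH, cat. Me3SiOTf, −78 °C) gives the PMB ether allyl ester F9.
  - Pd(PPh3)4/morpholine releases 10.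

**Step 17.**
- What may go wrong: poor facial selectivity at the ring ketone. If the reagent enters on the ethyl face, the alkoxide lies cis to the ester and lactonises. Enolisation to the dienolate is the second risk.
- Fallback: it sets out from 10 and 21 and returns at 27. The carbinol centre is set by chelation in an open chain, where the only large group next to the carbonyl is quaternary C7.
  - Iodide 21 with t-BuLi gives the alkenyllithium F10.
  - F10 adds to amide F1 to give the enone F11.
  - 2-Methylidenebutylmagnesium bromide with MgBr2·OEt2 (CH2Cl2/Et2O, −78 °C) adds to the chelated ketone anti to C7 and gives the tertiary alcohol F12. After ring closure this is the configuration of 27.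
  - Ring-closing metathesis (second-generation Hoveyda–Grubbs catalyst) gives the cyclohexenol F13. No terminal vinyl group is present yet to compete.
  - HF·pyridine gives the diol F14; Dess–Martin oxidation gives the hydroxy aldehyde F15 (in equilibrium with its lactol); excess Ph3P=CH2 gives 27.

**Step 22.**
- What may go wrong: erosion of E selectivity with the semi-stabilised sulfonyl anion, and capture of the intermediate β-alkoxide by the neighbouring ester (lactone formation) before Smiles rearrangement.
- Fallback: it sets out from 34 and returns at 35. Takai iodo-olefination (CrCl2, CHI3, THF, 0 °C; divalent chromium, E-selective, no free alkoxide) gives the (E)-alkenyl iodide F16. Suzuki–Miyaura coupling with PhB(OH)2 (Pd(PPh3)4, K3PO4, THF/H2O) gives 35 with retention.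

Further compounds

F1 | step 18 | (2S,3R,4E)-2-ethyl-N-methoxy-3-(methoxycarbonyl)-2-{[(4-methoxybenzyl)oxy]methyl}-N,3-dimethylhex-4-enamide | C/C=C/[C@@](C)(C(=O)OC)[C@@](C(=O)N(C)OC)(CC)COCc1ccc(OC)cc1
F2 | step 18 | C7 aldehyde: amide F1 with a formyl group in place of the propenyl group | O=C[C@@](C)(C(=O)OC)[C@@](C(=O)N(C)OC)(CC)COCc1ccc(OC)cc1
F3 | step 18 | allylsilane: amide F1 with CH=C(Et)CH2SiMe3 in place of the propenyl group (mixture of alkene isomers) | C[Si](C)(C)CC(CC)=C[C@@](C)(C(=O)OC)[C@@](C(=O)N(C)OC)(CC)COCc1ccc(OC)cc1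
F4 | step 18 | enone: the (2Z,4R)-4-methylhexa-2,5-dien-2-yl ketone derived from F3 | C=C[C@@H](C)/C=C(/C)C(=O)[C@](CC)(COCc1ccc(OC)cc1)[C@](C)(C(=O)OC)C=C(CC)C[Si](C)(C)C
F5 | step 18 | cyclohexanone: the C5 ketone corresponding to enolate 29 (both C4 epimers) | C=C(CC)[C@H]1[C@H]([C@H](C)C=C)C(C)C(=O)[C@@](COCc2ccc(OC)cc2)(CC)[C@]1(C)C(=O)OC
F6 | step 7 | methyl (2E,4R)-4-hydroxy-2-methylpent-2-enoate | O[C@H](C)/C=C(\C)C(=O)OC
F7 | step 7 | allyl (2E)-2-ethyl-3-{[(2S,3E)-5-methoxy-4-methyl-5-oxopent-3-en-2-yl]oxy}prop-2-enoate | C=CCOC(=O)/C(CC)=C/O[C@@H](C)/C=C(\C)C(=O)OC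
F8 | step 7 | 1-allyl 4-methyl (2S,3R)-2-ethyl-2-formyl-3-methyl-3-[(1E)-prop-1-en-1-yl]butanedioate | C/C=C/[C@@](C)(C(=O)OC)[C@@](C(=O)OCC=C)(CC)C=O
F9 | step 7 | allyl ester of acid 10 | C/C=C/[C@@](C)(C(=O)OC)[C@@](C(=O)OCC=C)(CC)COCc1ccc(OC)cc1
F10 | step 17 | alkenyllithium from 21, lithium cis to the CH(CH3)CH2OSi carbon | [Li]/C(C)=C\[C@H](C)CO[Si](C)(C)C(C)(C)C
F11 | step 17 | enone from F1 and F10 (silyl ether side chain, propenyl group on C7) | CC(C)(C)[Si](C)(C)OC[C@@H](C)/C=C(/C)C(=O)[C@](CC)(COCc1ccc(OC)cc1)[C@](C)(C(=O)OC)/C=C/C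
F12 | step 17 | open-chain tertiary alcohol from F11 (2-methylidenebutyl group on the carbinol carbon) | O[C@](/C(C)=C\[C@H](C)CO[Si](C)(C)C(C)(C)C)(CC(=C)CC)[C@](CC)(COCc1ccc(OC)cc1)[C@](C)(C(=O)OC)/C=C/C
F13 | step 17 | cyclohexenol: 27 with CH2OSi(t-Bu)Me2 in place of the vinyl group | O[C@]1(/C(C)=C\[C@H](C)CO[Si](C)(C)C(C)(C)C)CC(CC)=C[C@@](C)(C(=O)OC)[C@@]1(CC)COCc1ccc(OC)cc1
F14 | step 17 | diol: 27 with CH2OH in place of the vinyl group | O[C@]1(/C(C)=C\[C@H](C)CO)CC(CC)=C[C@@](C)(C(=O)OC)[C@@]1(CC)COCc1ccc(OC)cc1
F15 | step 17 | hydroxy aldehyde: 27 with CHO in place of the vinyl group (open form of the lactol) | O[C@]1(/C(C)=C\[C@H](C)C=O)CC(CC)=C[C@@](C)(C(=O)OC)[C@@]1(CC)COCc1ccc(OC)cc1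
F16 | step 22 | methyl (3R,3aS,6R,7R,7aR)-1,6-diethyl-6-[(E)-2-iodoethenyl]-3,4,7-trimethyl-3a,6,7,7a-tetrahydro-3H-indene-7-carboxylate | CCC1=C[C@@H](C)[C@@H]2C(C)=C[C@@](/C=C/I)(CC)[C@](C)(C(=O)OC)[C@@H]12
A1 | alternative 1 | (Z)-alkenyl iodide: cyclopentene with the (1Z)-1-iodoprop-1-en-2-yl group on C3a and the C7 ester chain ending in (E)-C(Et)=CH–CH2Ph | CCC1=C[C@@H](C)[C@H](/C(C)=C\I)[C@H]1[C@@](C)(C(=O)OC)/C(CC)=C/Cc1ccccc1
A2 | alternative 1 | methyl ester of 36 (identical with 35) | CCC1=C[C@@H](C)[C@@H]2C(C)=C[C@@](/C=C/c3ccccc3)(CC)[C@](C)(C(=O)OC)[C@@H]12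
A3 | alternative 2 | 4-{[(4-methoxybenzyl)oxy]methyl}-3,6-dimethyl-2H-pyran-2-one | Cc1cc(COCc2ccc(OC)cc2)c(C)c(=O)o1
A4 | alternative 2 | (4R)-4-benzyl-3-[(2E)-pent-2-enoyl]-1,3-oxazolidin-2-one | CC/C=C/C(=O)N1[C@H](Cc2ccccc2)COC1=O
A5 | alternative 2 | endo bicyclic lactone adduct (2-oxabicyclo[2.2.2]oct-5-en-3-one) | C[C@]12C(=O)O[C@](C)(C=C1COCc3ccc(OC)cc3)[C@@H](CC)[C@@H]2C(=O)N4[C@H](Cc5ccccc5)COC4=O
A6 | alternative 3 | acyclic pentaene methyl ester with a divinyl carbon at C6 | C=CC(C=C)(CC)[C@](C)(C(=O)OC)[C@@H](C(=C)CC)[C@@H](C(C)=C)[C@H](C)C=C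
A7 | alternative 3 | methyl (3R,3aS,6S,7R,7aR)-6-ethenyl-1,6-diethyl-3,4,7-trimethyl-3a,6,7,7a-tetrahydro-3H-indene-7-carboxylate | CCC1=C[C@@H](C)[C@@H]2C(C)=C[C@@](C=C)(CC)[C@](C)(C(=O)OC)[C@@H]12
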